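I began from late times, from the last readings of the earlier runs.

all flasks: gas phase 0.76 mM (held); catalyst 1.5 mM
- alpha: starting material 0.010 M; added ligand 0.95 mM; run made earlier
- eta: starting material 0.010 M; added ligand 3.8 mM; run made earlier
- gamma: starting material 0.020 M; added ligand 1.9 mM; run made earlier
- flask: starting material 0.010 M; added ligand 1.9 mM; time 3.0 d

| run | time / d | target / % | starting material / % |
|---|---|---|---|
| alpha | 0.250 | 3.0 | 97.8 |
| alpha | 0.417 | 2.8 | 96.1 |
| alpha | 0.625 | 5.0 | 94.7 |
| alpha | 1.04 | 7.7 | 92.8 |
| alpha | 1.67 | 12.3 | 85.6 |
| alpha | 2.50 | 18.2 | 78.7 |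
| alpha | 4.00 | 23.1 | 70.2 |
| eta | 0.250 | 0.8 | 98.5 |
| eta | 0.417 | 0.2 | 98.3 |
| eta | 0.625 | 0.2 | 98.2 |
| eta | 1.04 | 0.7 | 98.7 |
| eta | 1.67 | 1.6 | 96.4 |
| eta | 2.50 | 3.8 | 96.7 |
| eta | 4.00 | 4.7 | 93.7 |
| gamma | 0.625 | 2.4 | 96.4 |
| gamma | 1.25 | 5.1 | 95.7 |
| gamma | 2.00 | 8.3 | 93.3 |
| gamma | 3.00 | 10.0 | 87.5 |
| gamma | 4.00 | 11.5 | 82.9 |

(readings scatter by 1 percentage point)
- at the start none of the gas is dissolved
- steps under discussion: gas phase <-> dissolved gas; starting material + dissolved gas + catalyst -> catalyst + target; catalyst + added ligand <-> idle complex; dissolved gas + target -> over-reaction product; dissolved gas -> decomposed reagent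
- larch: doubling the saturation concentration of gas phase, all else as stated
- oak: doubling the transfer coefficient of the gas phase, all else as stated
- alder: doubling the amount of catalyst, all else as stated
- amount of target at 3.0 d, in percent of the starting material charged
- concentration of dissolved gas in solution at 20 h, in percent of saturation
- the change that raises the amount of target at 3.0 d, in percent of the starting material charged most ("none" if none brings more than 2 percentage points) (larch / oak / alder / none)
- amount of target at 3.0 d, in percent of the starting material charged, after oak

1. I took the loss of starting material as pseudo-first-order, with the gas near steady. The last readings gave a rate constant k of 0.0885 d⁻¹ for alpha and 0.0469 d⁻¹ for gamma.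

2. As the zero of my scale I let each added ligand tie up one catalyst completely. Alpha then kept 0.550 mM of free catalyst, which gave a first κ, the rate constant per unit of free catalyst, of 161 L mol⁻¹ d⁻¹.

3. Gamma has more ligand than catalyst, so it stood at zero free catalyst on that scale, yet it ran. Its rate implied 0.292 mM free, and so a binding constant K of 5.99 mM⁻¹.

4. The flask has gamma's catalyst and ligand. If the loss is first order in starting material, its percentages are gamma's, so I committed to gamma's reading at 3.00 d: 10.0%.

5. Step 2 was the weak link, since with that K alpha holds 0.727 mM free, more than the 0.550 mM I had set. The reforged κ, the rate constant per unit of free catalyst, is 122 L mol⁻¹ d⁻¹, which puts 0.385 mM free in the flask.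

6. Alder leaves at least 1.10 mM free, 2.86 times my estimate for the flask, more than the factor of 2 that doubled dissolved gas gives a step first order in it. I chose alder.

The forecast gave 11% of target (9% to 13.5%), above my 10.0%, with dissolved gas at 73% of saturation at 20 h (50% to 92%), alder as the best change and 12.5% of target after oak (10.5% to 16%): “doubling the catalyst should free far more of it”.

The flask gave 10.1% of target, dissolved gas at 90.8% of saturation at 20 h, 18 percentage points above the forecast, alder as the best change (a gain of 19 points) and 10.6% of target after oak.

    gas phase ⇌ dissolved gas, rate k1*(csat - [dissolved gas]) (kL = 0.383 h⁻¹)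
    starting material + dissolved gas + catalyst → catalyst + target (k = 8180 L² mol⁻² h⁻¹)
    catalyst + added ligand ⇌ idle complex, settled at all times (K = 4300 L mol⁻¹)
    dissolved gas + target → over-reaction product (k = 10.5 L mol⁻¹ h⁻¹)
    dissolved gas → decomposed reagent (k = 0.00772 h⁻¹)

At 3.00 d the flask's starting material had a half-life of 15 d by the catalysed step, longer than the 3.0 d of the run, and 87% of it stood; κ with the 0.354 mM of free catalyst there gives 16.1 d. For the neighbour flask with 0.0037 M of catalyst, κ with the excess of catalyst over ligand, 1.80 mM, gives a loss of starting material of 48.1%, and that flask lost 46.3%.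

(The earlier runs and the new flask stem from a simulated flask with made-up constants.)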